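**Plan**
1. Numbering: elemanolide numbering, saturated-lactone half unprimed, butenolide half primed. Cuts: C7'=C11' and O–C12' (butenolide), C13–C13' (link), C7–C11 and O–C12 (cis-lactone), and in each cyclohexane C6–C7 together with C5–C10.
2. Enabling feature: in ring C5–C6–C7–C8–C9–C10 the lactone oxygen on C8 and the isopropenyl-bearing C5 are 1,4 to each other, next to quaternary C10. This is the pattern of a "para" Diels–Alder adduct of a 2-silyloxydiene C7=C8(OSi)–C9=C10 with methyl vinyl ketone (C5=C6). A slender alkynyl group stands in for the C10 vinyl group so that it can sit "inside" the s-cis diene and no second diene exists.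
3. Forward: acetylacetone → (Z)-enynone → silyloxydiene; one asymmetric Diels–Alder reaction per half (the two halves need antipodal cyclohexanes); Wittig reaction and semi-hydrogenation reveal isopropenyl and vinyl.
4. Saturated half: C7 alkylation, reduction/cis-lactonisation, α-methylenation, selenol addition, radical addition to a phosphonoacrylate. Butenolide half: α-oximino ketone → α-ketol. Union: Mitsunobu esterification, then intramolecular Horner–Wadsworth–Emmons closure.
5. Stereochemistry: C5/C10 relative from the endo rule plus the (Z)-diene geometry, absolute from the catalyst antipode; C7 by equilibration; C8 by equatorial hydride attack; C11 by convex-face protonation; C8' by hydride attack followed by Mitsunobu inversion.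

Key step: step 4

Remark: the (S)-oxazaborolidinium ion is assumed to give the (5S,10S) series; if the sense of induction is the opposite, the catalyst antipodes of steps 4 and 13 are exchanged.

**Step 1**
Reactants: 1 pentane-2,4-dione; 2 trifluoromethanesulfonic anhydride
Product: 3 (2Z)-4-oxopent-2-en-2-yl trifluoromethanesulfonate
Conditions: NaH, 1,2-dimethoxyethane, 0 °C; then (CF3SO2)2O, −20 °C
Reagents that add atoms: trifluoromethanesulfonic anhydride, O=S(=O)(OS(=O)(=O)C(F)(F)F)C(F)(F)F
Why: O-sulfonylation of the chelated, U-shaped sodium enolate of the 1,3-diketone (enol triflate formation) should place the triflate cis to the acetyl group.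

**Step 2**
Reactants: 3 enol triflate; 4 ethynyl(trimethyl)silane
Product: 5 (3Z)-4-methyl-6-(trimethylsilyl)hex-3-en-5-yn-2-one
Conditions: Pd(PPh3)2Cl2 (3 mol %), CuI (6 mol %), i-Pr2NH, THF, 0 °C → rt
Reagents that add atoms: ethynyl(trimethyl)silane, C#C[Si](C)(C)C
Why: Sonogashira coupling of an electron-poor vinyl triflate proceeds with retention of alkene geometry, so the alkynyl group should end cis to the acetyl group.

**Step 3**
Reactants: 5 enynone; 6 tert-butyldimethylsilyl trifluoromethanesulfonate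
Product: 7 tert-butyl(dimethyl){[(3Z)-4-methyl-6-(trimethylsilyl)hexa-1,3-dien-5-yn-2-yl]oxy}silane
Conditions: Et3N, CH2Cl2, −78 → 0 °C
Reagents that add atoms: tert-butyldimethylsilyl trifluoromethanesulfonate, CC(C)(C)[Si](C)(C)OS(=O)(=O)C(F)(F)F
Why: Soft enolisation of the methyl ketone (silyl enol ether formation) should give the cross-conjugated 2-silyloxydiene without touching the C9=C10 geometry, because the γ-methyl group is trans to the carbonyl group.

**Step 4**
Reactants: 7 silyloxydiene; 8 but-3-en-2-one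
Product: 9 1-[(1R,2R)-4-[(tert-butyldimethylsilyl)oxy]-2-methyl-2-[(trimethylsilyl)ethynyl]cyclohex-3-en-1-yl]ethan-1-one (acetyl cis to methyl)
Conditions: (S)-1-(2-methylphenyl)-3,3-diphenyl-tetrahydro-1H,3H-pyrrolo[1,2-c][1,3,2]oxazaborole (20 mol %), HN(SO2CF3)2 (16 mol %), CH2Cl2, −78 → −40 °C
Reagents that add atoms: but-3-en-2-one, C=CC(C)=O
Why: The protonated oxazaborolidine binds the ketone oxygen of 8 and lowers its LUMO, so the enol-ether terminus C7 of 7 bonds to the β-carbon C6 first and the C5–C10 bond follows in the same asynchronous, suprafacial [4+2] event, which closes the six-membered ring as a cyclohexene carrying the new C8=C9 silyl enol ether. The closest known reaction types are the chiral oxazaborolidinium-catalysed Diels–Alder reaction of 2-silyloxy-1,3-dienes with enones and Lewis-acid Diels–Alder reactions of 4,4-disubstituted 2-silyloxydienes that create a quaternary carbon. The "para" regiochemistry (acetyl 1,4 to OSi) follows from the 2-silyloxy donor, and site selectivity is secured because the alkyne offers no second diene. The endo transition state places the acetyl group cis to the "outside" methyl group and trans to the "inside" alkynyl group, so the (3Z) geometry of 7 is translated into the C5/C10 relationship; the slender alkynyl group is what lets the s-cis conformer form. The absolute configuration of both centres is set by the enone face left open by the catalyst.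

**Step 5**
Reactants: 9 cycloadduct; 10 methyltriphenylphosphonium bromide
Product: 12 (3R,4S)-3-ethynyl-3-methyl-4-(prop-1-en-2-yl)cyclohexan-1-one, via isopropenyl bis-silyl intermediate 11 (not isolated)
Conditions: Ph3PCH3Br, KN(SiMe3)2, THF, 0 °C → rt; then Bu4NF, AcOH, THF, 0 °C
Reagents that add atoms: methyltriphenylphosphonium bromide, C[P+](c1ccccc1)(c1ccccc1)c1ccccc1.[Br-]
Why: Wittig methylenation should convert the acetyl group into the isopropenyl group while the C8 ketone is still masked as its silyl enol ether, and buffered fluoride then cleaves both the O–Si and the C(sp)–Si bond.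

**Step 6**
Reactants: 12 alkynyl ketone
Product: 13 (3S,4S)-3-ethenyl-3-methyl-4-(prop-1-en-2-yl)cyclohexan-1-one
Conditions: H2 (1 atm), Pd/CaCO3 poisoned with Pb(OAc)2, quinoline, EtOAc, rt
Reagents that add atoms: none
Why: Lindlar semi-hydrogenation should stop at the alkene for a terminal alkyne and leave the 1,1-disubstituted alkene and the ketone untouched.

**Step 7**
Reactants: 13 ketone; 14 methyl bromoacetate
Product: 15 methyl 2-[(1R,4S,5S)-4-ethenyl-4-methyl-2-oxo-5-(prop-1-en-2-yl)cyclohexyl]acetate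
Conditions: LiN(i-Pr)2, THF, −78 °C; BrCH2CO2Me, −78 → 0 °C; then DBU (cat.), CH2Cl2, rt
Reagents that add atoms: methyl bromoacetate, COC(=O)CBr
Why: Kinetic deprotonation should occur at C7 because C9 is neopentylic, enolate alkylation installs C11/C12, and base equilibration places the side chain equatorial (cis to isopropenyl), which is the C7 configuration of the target.

**Step 8**
Reactants: 15 keto ester
Product: 17 (3aR,5S,6S,7aR)-6-ethenyl-6-methyl-5-(prop-1-en-2-yl)hexahydro-1-benzofuran-2(3H)-one, via axial hydroxy ester 16 (not isolated)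
Conditions: LiBH(s-Bu)3, THF, −78 °C; then aq. NH4Cl; p-TsOH·H2O (cat.), CH2Cl2, rt
Reagents that add atoms: none
Why: The bulky hydride should attack from the equatorial side (the axial C10 methyl blocks the other face), and the axial C8 alkoxide, cis to the C7 side chain, closes the cis-fused γ-lactone (diastereoselective ketone reduction/lactonisation).

**Step 9**
Reactants: 17 lactone; 18 N,N-dimethylmethaniminium iodide; 19 iodomethane
Product: 22 (3aR,5S,6S,7aR)-6-ethenyl-6-methyl-3-methylidene-5-(prop-1-en-2-yl)hexahydro-1-benzofuran-2(3H)-one, via Mannich base 20 (not isolated), via methiodide 21 (not isolated)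
Conditions: LiN(i-Pr)2, THF, −78 °C; CH2=NMe2+ I−, −78 °C → rt; then MeI, MeOH, rt; then aq. NaHCO3, CH2Cl2
Reagents that add atoms: N,N-dimethylmethaniminium iodide, C=[N+](C)C.[I-]; iodomethane, CI (its methyl group is carried only by intermediate 21)
Why: Mannich reaction of the lactone enolate, quaternisation and E1cB elimination is the standard α-methylenation of γ-lactones.

**Step 10**
Reactants: 22 α-methylene lactone; 23 benzeneselenol
Product: 24 (3S,3aR,5S,6S,7aR)-6-ethenyl-6-methyl-3-[(phenylselanyl)methyl]-5-(prop-1-en-2-yl)hexahydro-1-benzofuran-2(3H)-one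
Conditions: PhSeH, Et3N (10 mol %), CH2Cl2, −20 °C
Reagents that add atoms: benzeneselenol, [SeH]c1ccccc1
Why: Selenol Michael addition is followed by kinetic protonation of the enolate from the convex face of the cis-fused bicycle, which should set C11 with H11 cis to H7 and H8.

**Step 11**
Reactants: 24 selenide; 25 ethyl 2-(diethoxyphosphoryl)prop-2-enoate
Product: 26 ethyl 2-(diethoxyphosphoryl)-4-[(3S,3aR,5S,6S,7aR)-6-ethenyl-6-methyl-2-oxo-5-(prop-1-en-2-yl)octahydro-1-benzofuran-3-yl]butanoate (both epimers at the phosphonate carbon)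
Conditions: (Me3Si)3SiH (slow addition), AIBN (cat.), 25 (3 equiv), benzene, 80 °C
Reagents that add atoms: ethyl 2-(diethoxyphosphoryl)prop-2-enoate, C=C(C(=O)OCC)P(=O)(OCC)OCC
Why: Giese-type radical conjugate addition: the nucleophilic primary C13 radical released from the selenide should add to the doubly activated acrylate to form C13–C13', and the stabilised adduct radical takes hydrogen from the silane without touching C11.

**Step 12**
Reactants: 26 phosphono ester; 27 lithium hydroxide
Product: 29 2-(diethoxyphosphoryl)-4-[(3S,3aR,5S,6S,7aR)-6-ethenyl-6-methyl-2-oxo-5-(prop-1-en-2-yl)octahydro-1-benzofuran-3-yl]butanoic acid, via ring-opened dilithium dicarboxylate 28 (not isolated)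
Conditions: LiOH, THF/H2O, 0 °C → rt; then 1 M HCl to pH 2, rt
Reagents that add atoms: lithium hydroxide, [Li+].[OH-]
Why: Saponification of the activated ethyl ester (the lactone opens as well) and acidification, on which the cis-γ-hydroxy acid re-closes, should give the free phosphono acid without enolisation at C11.

**Step 13**
Reactants: 7 silyloxydiene; 8 but-3-en-2-one
Product: 30 1-[(1S,2S)-4-[(tert-butyldimethylsilyl)oxy]-2-methyl-2-[(trimethylsilyl)ethynyl]cyclohex-3-en-1-yl]ethan-1-one (enantiomer of 9)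
Conditions: (R)-1-(2-methylphenyl)-3,3-diphenyl-tetrahydro-1H,3H-pyrrolo[1,2-c][1,3,2]oxazaborole (20 mol %), HN(SO2CF3)2 (16 mol %), CH2Cl2, −78 → −40 °C
Reagents that add atoms: but-3-en-2-one, C=CC(C)=O
Why: The same endo Diels–Alder reaction as in step 4 with the mirror-image catalyst should deliver the antipodal cyclohexene needed for the butenolide half.

**Step 14**
Reactants: 30 cycloadduct; 10 methyltriphenylphosphonium bromide
Product: 32 (3S,4R)-3-ethynyl-3-methyl-4-(prop-1-en-2-yl)cyclohexan-1-one, via isopropenyl bis-silyl intermediate 31 (not isolated)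
Conditions: Ph3PCH3Br, KN(SiMe3)2, THF, 0 °C → rt; then Bu4NF, AcOH, THF, 0 °C
Reagents that add atoms: methyltriphenylphosphonium bromide, C[P+](c1ccccc1)(c1ccccc1)c1ccccc1.[Br-]
Why: Wittig methylenation and fluoride desilylation as in step 5.

**Step 15**
Reactants: 32 alkynyl ketone
Product: 33 (3R,4R)-3-ethenyl-3-methyl-4-(prop-1-en-2-yl)cyclohexan-1-one
Conditions: H2 (1 atm), Pd/CaCO3 poisoned with Pb(OAc)2, quinoline, EtOAc, rt
Reagents that add atoms: none
Why: Lindlar semi-hydrogenation as in step 6.

**Step 16**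
Reactants: 33 ketone; 34 3-methylbutyl nitrite
Product: 35 (4R,5R)-5-ethenyl-2-(hydroxyimino)-5-methyl-4-(prop-1-en-2-yl)cyclohexan-1-one
Conditions: t-BuOK, THF/t-BuOH, 0 °C
Reagents that add atoms: 3-methylbutyl nitrite, CC(C)CCON=O
Why: Base-mediated α-nitrosation (oximation) should occur at the unhindered C7' methylene and not at neopentylic C9', giving an α-oximino ketone that masks the future C7' carbonyl group.

**Step 17**
Reactants: 35 α-oximino ketone
Product: 36 (1S,4R,5R)-5-ethenyl-2-(hydroxyimino)-5-methyl-4-(prop-1-en-2-yl)cyclohexan-1-ol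
Conditions: NaBH4, CeCl3·7H2O, MeOH, −40 °C
Reagents that add atoms: none
Why: Luche-type 1,2-reduction leaves the oxime untouched and, by equatorial hydride attack, should give the axial C8' alcohol (cis to the C10' methyl group).

**Step 18**
Reactants: 36 hydroxy oxime; 37 water
Product: 38 (2S,4R,5R)-4-ethenyl-2-hydroxy-4-methyl-5-(prop-1-en-2-yl)cyclohexan-1-one
Conditions: TiCl3 (aq.), NH4OAc, 1,4-dioxane/H2O, rt
Reagents that add atoms: water, O
Why: Buffered reductive deoximation (N–O cleavage, imine hydrolysis) should unmask the C7' ketone and complete a 1,2-carbonyl transposition to the α-ketol.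

**Step 19**
Reactants: 38 α-ketol; 29 phosphono acid
Product: 39 (1R,4R,5R)-5-ethenyl-5-methyl-2-oxo-4-(prop-1-en-2-yl)cyclohexyl 2-(diethoxyphosphoryl)-4-[(3S,3aR,5S,6S,7aR)-6-ethenyl-6-methyl-2-oxo-5-(prop-1-en-2-yl)octahydro-1-benzofuran-3-yl]butanoate
Conditions: PPh3, diisopropyl azodicarboxylate, toluene, 0 °C → rt
Reagents that add atoms: none
Why: Mitsunobu esterification: the axial, carbonyl-activated C8' alcohol should be displaced by the carboxylate with inversion, giving the equatorial (8'R) ester and joining the two halves.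

**Step 20**
Reactants: 39 keto phosphonate
Product: 40 target CNP0332736.1
Conditions: LiBr, Et3N, THF, 0 °C → rt
Reagents that add atoms: none
Why: Intramolecular Horner–Wadsworth–Emmons reaction of the phosphonate carbanion with the adjacent C7' ketone should close the five-membered butenolide and form the tetrasubstituted C7'=C11' bond under conditions too mild to enolise either lactone.

**Compound list**
1 | pentane-2,4-dione | CC(=O)CC(C)=O | starting material
2 | trifluoromethanesulfonic anhydride | O=S(=O)(OS(=O)(=O)C(F)(F)F)C(F)(F)F | starting material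
3 | (2Z)-4-oxopent-2-en-2-yl trifluoromethanesulfonate | CC(=O)/C=C(/C)OS(=O)(=O)C(F)(F)F | intermediate
4 | ethynyl(trimethyl)silane | C#C[Si](C)(C)C | starting material
5 | (3Z)-4-methyl-6-(trimethylsilyl)hex-3-en-5-yn-2-one | CC(=O)/C=C(/C)C#C[Si](C)(C)C | intermediate
6 | tert-butyldimethylsilyl trifluoromethanesulfonate | CC(C)(C)[Si](C)(C)OS(=O)(=O)C(F)(F)F | starting material
7 | tert-butyl(dimethyl){[(3Z)-4-methyl-6-(trimethylsilyl)hexa-1,3-dien-5-yn-2-yl]oxy}silane | C=C(O[Si](C)(C)C(C)(C)C)/C=C(/C)C#C[Si](C)(C)C | intermediate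
8 | but-3-en-2-one | C=CC(C)=O | starting material
9 | 1-[(1R,2R)-4-[(tert-butyldimethylsilyl)oxy]-2-methyl-2-[(trimethylsilyl)ethynyl]cyclohex-3-en-1-yl]ethan-1-one | C[Si](C)(C)C#C[C@]1(C)C=C(O[Si](C)(C)C(C)(C)C)CC[C@H]1C(C)=O | intermediate
10 | methyltriphenylphosphonium bromide | C[P+](c1ccccc1)(c1ccccc1)c1ccccc1.[Br-] | starting material
11 | isopropenyl analogue of 9 (acetyl replaced by prop-1-en-2-yl, both silyl groups in place) | C[Si](C)(C)C#C[C@]1(C)C=C(O[Si](C)(C)C(C)(C)C)CC[C@H]1C(C)=C | intermediate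
12 | (3R,4S)-3-ethynyl-3-methyl-4-(prop-1-en-2-yl)cyclohexan-1-one | O=C1C[C@@](C)(C#C)[C@H](C(=C)C)CC1 | intermediate
13 | (3S,4S)-3-ethenyl-3-methyl-4-(prop-1-en-2-yl)cyclohexan-1-one | O=C1C[C@@](C)(C=C)[C@H](C(=C)C)CC1 | intermediate
14 | methyl bromoacetate | COC(=O)CBr | starting material
15 | methyl 2-[(1R,4S,5S)-4-ethenyl-4-methyl-2-oxo-5-(prop-1-en-2-yl)cyclohexyl]acetate | O=C1C[C@@](C)(C=C)[C@H](C(=C)C)C[C@@H]1CC(=O)OC | intermediate
16 | methyl 2-[(1R,2R,4S,5S)-4-ethenyl-2-hydroxy-4-methyl-5-(prop-1-en-2-yl)cyclohexyl]acetate (axial OH) | COC(=O)C[C@H]1C[C@@H](C(=C)C)[C@](C)(C=C)C[C@H]1O | intermediate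
17 | (3aR,5S,6S,7aR)-6-ethenyl-6-methyl-5-(prop-1-en-2-yl)hexahydro-1-benzofuran-2(3H)-one | C1C(=O)O[C@@H]2C[C@@](C)(C=C)[C@H](C(=C)C)C[C@H]12 | intermediate
18 | N,N-dimethylmethaniminium iodide | C=[N+](C)C.[I-] | starting material
19 | iodomethane | CI | starting material
20 | 3-[(dimethylamino)methyl] derivative of 17 (aminomethyl group on the convex face) | CN(C)C[C@H]1C(=O)O[C@@H]2C[C@@](C)(C=C)[C@H](C(=C)C)C[C@H]12 | intermediate
21 | methiodide of 20 | C[N+](C)(C)C[C@H]1C(=O)O[C@@H]2C[C@@](C)(C=C)[C@H](C(=C)C)C[C@H]12.[I-] | intermediate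
22 | (3aR,5S,6S,7aR)-6-ethenyl-6-methyl-3-methylidene-5-(prop-1-en-2-yl)hexahydro-1-benzofuran-2(3H)-one | C=C1C(=O)O[C@@H]2C[C@@](C)(C=C)[C@H](C(=C)C)C[C@H]12 | intermediate
23 | benzeneselenol | [SeH]c1ccccc1 | starting material
24 | (3S,3aR,5S,6S,7aR)-6-ethenyl-6-methyl-3-[(phenylselanyl)methyl]-5-(prop-1-en-2-yl)hexahydro-1-benzofuran-2(3H)-one | c3ccccc3[Se]C[C@@H]1C(=O)O[C@@H]2C[C@@](C)(C=C)[C@H](C(=C)C)C[C@H]12 | intermediate
25 | ethyl 2-(diethoxyphosphoryl)prop-2-enoate | C=C(C(=O)OCC)P(=O)(OCC)OCC | starting material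
26 | ethyl 2-(diethoxyphosphoryl)-4-[(3S,3aR,5S,6S,7aR)-6-ethenyl-6-methyl-2-oxo-5-(prop-1-en-2-yl)octahydro-1-benzofuran-3-yl]butanoate | CCOC(=O)C(CC[C@@H]1C(=O)O[C@@H]2C[C@@](C)(C=C)[C@H](C(=C)C)C[C@H]12)P(=O)(OCC)OCC | intermediate
27 | lithium hydroxide | [Li+].[OH-] | starting material
28 | dilithium salt of the ring-opened hydroxy diacid from 26 | [Li+].[Li+].[O-]C(=O)C(CC[C@H](C([O-])=O)[C@H]1C[C@@H](C(=C)C)[C@](C)(C=C)C[C@H]1O)P(=O)(OCC)OCC | intermediate
29 | 2-(diethoxyphosphoryl)-4-[(3S,3aR,5S,6S,7aR)-6-ethenyl-6-methyl-2-oxo-5-(prop-1-en-2-yl)octahydro-1-benzofuran-3-yl]butanoic acid | OC(=O)C(CC[C@@H]1C(=O)O[C@@H]2C[C@@](C)(C=C)[C@H](C(=C)C)C[C@H]12)P(=O)(OCC)OCC | intermediate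
30 | 1-[(1S,2S)-4-[(tert-butyldimethylsilyl)oxy]-2-methyl-2-[(trimethylsilyl)ethynyl]cyclohex-3-en-1-yl]ethan-1-one | C[Si](C)(C)C#C[C@@]1(C)C=C(O[Si](C)(C)C(C)(C)C)CC[C@@H]1C(C)=O | intermediate
31 | isopropenyl analogue of 30 (enantiomer of 11) | C[Si](C)(C)C#C[C@@]1(C)C=C(O[Si](C)(C)C(C)(C)C)CC[C@@H]1C(C)=C | intermediate
32 | (3S,4R)-3-ethynyl-3-methyl-4-(prop-1-en-2-yl)cyclohexan-1-one | O=C1C[C@](C)(C#C)[C@@H](C(=C)C)CC1 | intermediate
33 | (3R,4R)-3-ethenyl-3-methyl-4-(prop-1-en-2-yl)cyclohexan-1-one | O=C1C[C@](C)(C=C)[C@@H](C(=C)C)CC1 | intermediate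
34 | 3-methylbutyl nitrite | CC(C)CCON=O | starting material
35 | (4R,5R)-5-ethenyl-2-(hydroxyimino)-5-methyl-4-(prop-1-en-2-yl)cyclohexan-1-one | O=C1C[C@](C)(C=C)[C@@H](C(=C)C)CC1=NO | intermediate
36 | (1S,4R,5R)-5-ethenyl-2-(hydroxyimino)-5-methyl-4-(prop-1-en-2-yl)cyclohexan-1-ol | O[C@H]1C[C@](C)(C=C)[C@@H](C(=C)C)CC1=NO | intermediate
37 | water | O | starting material
38 | (2S,4R,5R)-4-ethenyl-2-hydroxy-4-methyl-5-(prop-1-en-2-yl)cyclohexan-1-one | O=C1[C@@H](O)C[C@](C)(C=C)[C@@H](C(=C)C)C1 | intermediate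
39 | (1R,4R,5R)-5-ethenyl-5-methyl-2-oxo-4-(prop-1-en-2-yl)cyclohexyl ester of acid 29 | O=C1[C@H](OC(=O)C(CC[C@@H]2C(=O)O[C@@H]3C[C@@](C)(C=C)[C@H](C(=C)C)C[C@H]23)P(=O)(OCC)OCC)C[C@](C)(C=C)[C@@H](C(=C)C)C1 | intermediate
40 | (5R,6R,7aR)-6-ethenyl-3-{2-[(3S,3aR,5S,6S,7aR)-6-ethenyl-6-methyl-2-oxo-5-(prop-1-en-2-yl)octahydro-1-benzofuran-3-yl]ethyl}-6-methyl-5-(prop-1-en-2-yl)-5,6,7,7a-tetrahydro-1-benzofuran-2(4H)-one | C=C[C@@]1(C)C[C@H]2OC(=O)C(CC[C@@H]3C(=O)O[C@@H]4C[C@@](C)(C=C)[C@H](C(=C)C)C[C@H]34)=C2C[C@@H]1C(=C)C | target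

**Count**
Total steps: 20. Longest linear sequence: 14 steps (1–12, 19, 20).

**Steps most likely to fail**

Step 4 (and its mirror image, step 13). The cycloaddition may stall at the fully substituted diene terminus, may halt after the first C–C bond as an open-chain Michael adduct, or may lose endo or facial selectivity. The fallback sets out from 7 and uses a covalently bound chiral auxiliary in place of the catalyst. Et2AlCl-promoted Diels–Alder reaction of 7 with (4S)-3-acryloyl-4-benzyl-1,3-oxazolidin-2-one (a more reactive, chelated dienophile) should give the N-acyl oxazolidinone cycloadduct F1. Transamidation with Me(MeO)NH·HCl/AlMe3 should give the N-methoxy-N-methylamide F2, and MeMgBr converts it into the methyl ketone, which returns to the route at 9. The antipodal auxiliary would serve for 30.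

Step 19. The activated α-ketol may eliminate to an enone, or the hindered alcohol may be acylated with retention through an acyloxyphosphonium pathway. The fallback sets out from 38 and separates activation from displacement. MsCl/Et3N should give the α-keto mesylate F3, and SN2 displacement with the cesium carboxylate of 29 (Cs2CO3, DMF) proceeds with inversion and returns to the route at 39.

Step 11. The C13 radical may be reduced before it adds, or the acceptor may oligomerise. The fallback sets out from 22 and reverses the roles of the partners. Conjugate addition of 23 to 25 should give ethyl 2-(diethoxyphosphoryl)-3-(phenylselanyl)propanoate F4. Its primary radical ((Me3Si)3SiH, AIBN) adds to the exocyclic methylene of 22, and the C11 radical takes hydrogen from the convex face, which returns to the route at 26.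

**Further compounds**
F1 | step 4 | (4S)-4-benzyl-3-{[(1R,2R)-4-[(tert-butyldimethylsilyl)oxy]-2-methyl-2-[(trimethylsilyl)ethynyl]cyclohex-3-en-1-yl]carbonyl}-1,3-oxazolidin-2-one | C[Si](C)(C)C#C[C@]1(C)C=C(O[Si](C)(C)C(C)(C)C)CC[C@H]1C(=O)N2C(=O)OC[C@@H]2Cc2ccccc2
F2 | step 4 | (1R,2R)-4-[(tert-butyldimethylsilyl)oxy]-N-methoxy-N,2-dimethyl-2-[(trimethylsilyl)ethynyl]cyclohex-3-ene-1-carboxamide | C[Si](C)(C)C#C[C@]1(C)C=C(O[Si](C)(C)C(C)(C)C)CC[C@H]1C(=O)N(C)OC
F3 | step 19 | (1S,4R,5R)-5-ethenyl-5-methyl-2-oxo-4-(prop-1-en-2-yl)cyclohexyl methanesulfonate | O=C1[C@@H](OS(C)(=O)=O)C[C@](C)(C=C)[C@@H](C(=C)C)C1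
F4 | step 11 | ethyl 2-(diethoxyphosphoryl)-3-(phenylselanyl)propanoate | CCOC(=O)C(C[Se]c1ccccc1)P(=O)(OCC)OCC
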